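## Structural features

The target, C24H18O12, is a linear array of four benzene rings: ring A (3,5-dihydroxyphenyl) is joined through an ether oxygen to B1 of ring B, B4 of ring B is joined through a second ether oxygen to C1 of ring C, and C5 of ring C is bonded directly to D1 of ring D (2,4,6-trihydroxyphenyl). It contains twelve oxygen atoms, ten as free hydroxyls and two as ether bridges. There is no stereocentre, so none stand next to each other, and the hindered C5–D1 axis is not stereogenic because ring D is symmetric about its D1–D4 line. Rings B and C are both 1,2,3,5-tetraoxygenated, so the central B4–O–C1 ether is flanked by four hydroxyls (B3, B5, C2, C6) and the biaryl bond by four more (C4, C6, D2, D6). As free phenols all four rings are very electron-rich and are easily oxidised by air, especially in base, so the hydroxyls should travel as methyl ethers until the last step. The real difficulty is the diaryl ether carrying four ortho oxygens between two electron-rich rings, a bond that copper- or palladium-mediated etherification forms poorly; the tetra-ortho-substituted biaryl bond comes second. The key step exploits the position of B3–OH, B5–OH, C2–OH and C6–OH: each is ortho to the central ether oxygen, so each can be the remnant of a formyl group, and two formyl groups ortho to a fluoride are what allow the ether to be made by uncatalysed SNAr.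

## Logic of the disconnections

15 back to 14. Ten O–CH3 bonds are cut. The free polyphenol is too oxidation-prone to carry through metal catalysis, whereas methyl ethers tolerate every earlier reagent. The gain is one robust protecting group for all ten hydroxyls. The demand is a last step that cleaves ten alkyl–oxygen bonds and leaves the two aryl–O–aryl bridges intact.

14 back to 12 and 13. The A1–O bond of the outer ether is cut. Neither the phenol oxygen on B1 nor the ring A carbon has an ortho substituent, so an oxidative copper coupling of a phenol with an arylboronic acid fits. The gain is ring A as a bought piece. The demand is that the electron-rich phenol 12 is arylated faster than it is oxidised.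

12 back to 10. The B1–O bond is traced back to a B1–H bond. B1–H is the only C–H of 10 with two hydrogen neighbours, so a sterically governed borylation followed by oxidation can place the oxygen there. The gain is that ring B needs no handle during the ether synthesis and the oxidation. The demand is clean site selectivity and an oxidation that spares the methoxy-rich arenes.

10 back to 8 and 9. The C5–D1 biaryl bond is cut, which removes ring D as a bought boronic acid. The gain is convergence. The demand is a cross-coupling that forms a tetra-ortho-substituted biaryl from a boronic acid prone to protodeboronation.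

8 back to 7. The C5–Br bond is cut. In 7 only ring C has positions activated by three methoxy groups, so an electrophile finds it. This is also why ring A, another 1,3,5-trioxygenated ring, is attached only later. The two free positions of ring C are equivalent, so the demand is only to stop at one bromine.

7 back to 6. Four O–CH3 bonds are cut. The tetraol is air-sensitive and is capped in the same ether form as the oxygens of the bought pieces. The demand is exhaustive O-methylation without C-methylation.

6 back to 4 (through 5). The B3–O, B5–O, C2–O and C6–O bonds are cut and each becomes a ring–CHO bond. The four oxygens that crowd the ether are thus replaced by the groups that make the ether accessible. The gain is four oxygens in one operation with no protecting group. The demand is aryl rather than hydride migration at all four formyl groups.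

4 back to 2 and 3. The B4–O bond is cut. The B4 carbon of 3 carries fluoride between two formyl groups and is a strong SNAr acceptor, so the tetra-ortho-substituted ether forms by addition–elimination without a metal. The gain is two simple benzene building blocks. The demand is that the phenoxide of 2, weakened by its own formyl groups, still adds, and that aryloxide exchange on the activated product is avoided.

2 back to 1. The two C–CHO bonds at C2 and C6 of ring C are cut. The para position of 1 is blocked by methoxy, so a double ortho-formylation is the direct way. The demand is to drive the Duff reaction to the dialdehyde.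

## Other disconnections considered

Alternative 1: The cut runs through ring C at C3–C4, and one stage further back to a four-membered squarate-derived core. In the forward direction racemic cyclobutenone A1 would be heated in toluene or xylene. A 4π ring opening gives a dienylketene, 6π electrocyclisation joins the ketene carbon to the vinyl terminus (C3–C4), and tautomerisation gives the hydroquinone monosilyl ether A2 with C1–OSi, C4–OH, C2–OEt, C6–OMe and ring D at C5.
- In its favour: the C5–D1 bond would come from addition of an aryl-metal to a squarate carbonyl, not from a tetra-ortho cross-coupling. On that bond the alternative is better than step 6 of the chosen plan. The order of additions to the squarate fixes every oxygen position, and C1–O and C4–O emerge differentiated.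
- Against it: the central B4–O–C1 ether is not addressed. After desilylation a phenol flanked by two alkoxy groups must still be joined to a ring B carbon with two ortho oxygens. The realistic way is the formyl-activated SNAr and Baeyer–Villiger sequence of the chosen plan, reduced to two migrations. The free C4 hydroxyl needs an extra capping step.
- Comparison: on structure it solves the second-hardest bond and leaves the hardest. On mechanism a thermal pericyclic cascade without oxidant and without a migratory competition is at least the equal of a fourfold peracid oxidation. On step economy about five steps would be needed to reach A2 (rings C and D only), whereas the chosen plan reaches 10 (rings B, C and D) in six.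

Alternative 2: The cut is the D1–D2 bond of ring D, with ring D stored as a 4-methoxy-2-pyranone attached to ring C through a methylene group. In the forward direction Mg(OMe)2 in hot methanol would open pyranone A3 to a chelated keto ester. Its benzylic carbon (D1) attacks the ester carbon (D2) in a Claisen-type closure, and enolisation gives A4.
- In its favour: no biaryl coupling is needed, since the C5–D1 bond exists from the start as a benzylic C–C bond. This is again better than step 6 of the chosen plan. The closure mirrors polyketide folding. A4 already has two free ring D hydroxyls, so the last step would cleave eight methyl ethers and not ten, a small advantage.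
- Against it: ring D is formed last on the full A–B–C array, so the sensitive pyranone side chain or its precursor must be installed at the most hindered position of ring C and carried along. Adding the one-carbon unit, activating it and alkylating a pyranone would cost four or five steps where bromination and Suzuki coupling need two. The nucleophilic carbon in the closure is attached to a di-ortho-substituted aryl group, and reclosure to a pyranone is a plausible competitor. The central ether is again left to other chemistry.
- Comparison: structurally it trades a hindered cross-coupling for a hindered Claisen closure. Mechanistically both are ionic, base-mediated and well precedented. In step count it is clearly longer.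

Alternative 3: The cut runs through ring B at B5–B6 and B1–B2 (formed in a cycloaddition) and B4–B5 (formed in the closing electrocyclisation). In the forward direction racemic cyclobutenone A5 would be heated with aryloxyacetylene A6. 4π opening of A5 gives a vinylketene, regioselective (2+2) cycloaddition with A6 gives a vinylcyclobutenone, and 4π opening followed by 6π closure and tautomerisation gives A7 with B5–OH, B3–OEt and both ether oxygens in place.
- In its favour: this is the only alternative that answers the hard ether. The B4–O bond exists before ring B is aromatic, as an sp3 carbon–oxygen bond, so no hindered aryl–aryl etherification is needed. Ring A arrives with the alkyne, so the borylation and Chan–Lam steps vanish. On convergence it is better than the chosen plan.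
- Against it: A5 needs the complete ring C–D phenol, with the same tetra-ortho biaryl problem, then conversion to an aryloxyketene precursor and a ketene–alkyne cycloaddition. Its C4–H is enolisable. A6 is a thermally labile aryl ynol ether. The key step would thus combine two fragile partners at the most valuable stage. B3–OEt and B5–OH come out differentiated, which the target does not require.
- Comparison: on mechanism it is neutral and thermal with no oxidation, and its risks are ketene dimerisation and cycloaddition regiochemistry, against migratory aptitude in the chosen plan. On step economy the longest linear sequence would be similar, but the total number of steps is estimated to be higher, since three fragments must each be prepared.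

Key step: step 3

Remark: the target has twelve oxygen atoms (ten hydroxyls and two ether oxygens), so the key step installs four of twelve.
Remark: a formate formed on a ring lies meta to the remaining migrating carbon of that ring and gives it no resonance help. The assistance comes from the ether oxygen, as set out under step 3.
Remark: the ring A ether is formed from phenol 12 and (3,5-dimethoxyphenyl)boronic acid 13, with borylation and oxidation of ring B in one flask. Aryl pinacol boronates transmetalate sluggishly to copper, so this pairing is safer than coupling a pinacol boronate with a phenol, and it costs no extra step.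
Remark: compounds 1, 3, 9 and 13 are assumed to be purchasable. Ring C derives from 1 and ring B from 3.

## Steps

Step 1
Reactants: 1 4-methoxyphenol
Product: 2 2-hydroxy-5-methoxybenzene-1,3-dicarbaldehyde
Conditions: hexamethylenetetramine (4 equiv), TFA, reflux; then 4 M aq HCl, 25 °C
Reagents that add atoms: hexamethylenetetramine C1N2CN3CN1CN(C2)C3 (formyl carbons); water O (formyl oxygens)
Why: Duff reaction: iminium ions from protonated hexamethylenetetramine substitute both positions ortho to the hydroxyl (para is blocked by methoxy), the benzylic amines are oxidised to iminium ions by hydride transfer, and aqueous acid releases the two formyl groups. The hydroxyl outranks the methoxy group as director, so both aldehydes should flank the phenol oxygen.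

Step 2
Reactants: 2 2-hydroxy-5-methoxybenzene-1,3-dicarbaldehyde; 3 2-fluorobenzene-1,3-dicarbaldehyde
Product: 4 2-(2,6-diformylphenoxy)-5-methoxybenzene-1,3-dicarbaldehyde
Conditions: K2CO3 (1.5 equiv), 3 (1.1 equiv), dry DMF, 70 °C, argon
Reagents that add atoms: none
Why: Nucleophilic aromatic substitution by addition–elimination: the two ortho formyl groups of 3 stabilise the Meisenheimer adduct and fluoride is the best leaving group for a rate-limiting addition, so the tetra-ortho-substituted ether should form without a metal. Dry conditions, a small excess of 3 and moderate temperature are chosen because the phenoxide of 2 is a weakened nucleophile and the product is itself an activated aryl ether.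

Step 3
Reactants: 4 2-(2,6-diformylphenoxy)-5-methoxybenzene-1,3-dicarbaldehyde
Product: 6 2-(2,6-dihydroxyphenoxy)-5-methoxybenzene-1,3-diol, via tetraformate 5 (not isolated)
Conditions: mCPBA (6 equiv), CH2Cl2, 0 to 40 °C; aq Na2SO3 wash; then HCl (cat.), MeOH, 25 °C, argon
Reagents that add atoms: mCPBA OOC(=O)c1cccc(Cl)c1
Why: Each formyl group adds mCPBA to give a Criegee adduct, the ring carbon migrates from carbon to oxygen with loss of 3-chlorobenzoate, and four such events give tetraformate 5 with the new B3–O, B5–O, C2–O and C6–O bonds; acidic methanolysis then transfers the formyl groups to methanol. The closest known reaction type is the Baeyer–Villiger (Dakin-type) oxidation of 2-aryloxybenzaldehydes made by fluoride SNAr, which gives 2-aryloxyphenols; here it is run at four formyl groups of one molecule. No ring is closed and no stereocentre is created. The selectivity required is aryl over hydride migration at every site, and it rests on the ether oxygen: each migrating carbon is ortho to it, and its lone pair stabilises the electron-deficient migrating terminus. A formate already formed is meta to the other migrating carbon of its ring and gives no resonance help, but each formyl group removed from one ring stops drawing on the ether lone pair, so the other ring gains and later migrations should not be harder than the first. Neutral, anhydrous CH2Cl2 avoids aldehyde hydrates, which favour acid formation, and peroxy anions, which could attack the SNAr-active ipso carbons of 4. The phenols are freed only after the peracid has been destroyed, so the electron-rich tetraol 6 never meets the oxidant, and it is carried on under argon.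

Step 4
Reactants: 6 2-(2,6-dihydroxyphenoxy)-5-methoxybenzene-1,3-diol
Product: 7 2-(2,6-dimethoxyphenoxy)-1,3,5-trimethoxybenzene
Conditions: MeI (6 equiv), K2CO3 (6 equiv), acetone, 56 °C, argon
Reagents that add atoms: iodomethane CI
Why: Williamson ether synthesis: K2CO3 deprotonates the four phenols and the phenoxides attack MeI at oxygen (SN2); a carbonate base in acetone favours O- over C-methylation, and immediate capping removes the air sensitivity of 6.

Step 5
Reactants: 7 2-(2,6-dimethoxyphenoxy)-1,3,5-trimethoxybenzene
Product: 8 2-bromo-4-(2,6-dimethoxyphenoxy)-1,3,5-trimethoxybenzene
Conditions: NBS (1.0 equiv), MeCN, 0 °C, dark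
Reagents that add atoms: N-bromosuccinimide O=C1CCC(=O)N1Br
Why: Electrophilic aromatic bromination: the free positions of ring C are ortho, ortho and para to three methoxy groups, whereas those of ring B are activated by two at most, so one equivalent of NBS at 0 °C should brominate ring C once. The two free positions of ring C are equivalent, so only one monobromide can form.

Step 6
Reactants: 8 2-bromo-4-(2,6-dimethoxyphenoxy)-1,3,5-trimethoxybenzene; 9 (2,4,6-trimethoxyphenyl)boronic acid
Product: 10 3-(2,6-dimethoxyphenoxy)-2,2',4,4',6,6'-hexamethoxy-1,1'-biphenyl
Conditions: Pd(OAc)2 (5 mol %), SPhos (10 mol %), K3PO4 (3 equiv), 9 (2 equiv), toluene/H2O 10:1, 100 °C, argon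
Reagents that add atoms: none
Why: Suzuki–Miyaura coupling: Pd(OAc)2 is reduced in the flask to zerovalent palladium, which with the bulky, electron-rich biarylphosphine SPhos inserts into the hindered C–Br bond and promotes transmetalation and reductive elimination to the tetra-ortho-substituted biaryl; the excess of 9 offsets its protodeboronation. Ring D is symmetric, so the new axis creates no stereoisomers.

Step 7
Reactants: 10 3-(2,6-dimethoxyphenoxy)-2,2',4,4',6,6'-hexamethoxy-1,1'-biphenyl
Product: 12 4-[(2,2',4,4',6,6'-hexamethoxy-[1,1'-biphenyl]-3-yl)oxy]-3,5-dimethoxyphenol, via pinacol boronate 11 (not isolated)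
Conditions: [Ir(OMe)(cod)]2 (1.5 mol %), dtbpy (3 mol %), B2pin2 (1.0 equiv), THF, 80 °C; then KHSO5 (as 2KHSO5·KHSO4·K2SO4), acetone/H2O, 25 °C
Reagents that add atoms: potassium peroxymonosulfate [K+].[O-]S(=O)(=O)OO (hydroxyl oxygen of 12); bis(pinacolato)diboron CC1(C)OB(OC1(C)C)B1OC(C)(C)C(C)(C)O1 (boryl group of 11 only)
Why: Iridium-catalysed C–H borylation is governed by sterics: the B1–H bond para to the ether oxygen is the only C–H of 10 with two hydrogen neighbours, all others lying next to one or two methoxy groups, so boron should enter there. Peroxymonosulfate then converts the C–B bond into C–OH at the same carbon by a 1,2-shift of the aryl group from boron to oxygen.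

Step 8
Reactants: 12 4-[(2,2',4,4',6,6'-hexamethoxy-[1,1'-biphenyl]-3-yl)oxy]-3,5-dimethoxyphenol; 13 (3,5-dimethoxyphenyl)boronic acid
Product: 14 3-[4-(3,5-dimethoxyphenoxy)-2,6-dimethoxyphenoxy]-2,2',4,4',6,6'-hexamethoxy-1,1'-biphenyl
Conditions: Cu(OAc)2 (20 mol %), pyridine (5 equiv), 13 (2 equiv), 4 Å MS, CH2Cl2, O2 (1 atm), 25 °C
Reagents that add atoms: none
Why: Chan–Evans–Lam coupling: the phenoxide of 12 and the aryl group of 13 meet on divalent copper, oxidation to trivalent copper and reductive elimination form the aryl–oxygen bond, and O2 returns the copper to the divalent state. Neither partner has an ortho substituent at the reacting site.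

Step 9
Reactants: 14 3-[4-(3,5-dimethoxyphenoxy)-2,6-dimethoxyphenoxy]-2,2',4,4',6,6'-hexamethoxy-1,1'-biphenyl
Product: 15 3-[4-(3,5-dihydroxyphenoxy)-2,6-dihydroxyphenoxy]-[1,1'-biphenyl]-2,2',4,4',6,6'-hexol
Conditions: BBr3 (20 equiv), CH2Cl2, −78 to 25 °C; then H2O, 0 °C, argon
Reagents that add atoms: none
Why: Lewis acid ether cleavage: BBr3 coordinates each methoxy oxygen and bromide removes the methyl group by SN2 as MeBr; the diaryl ether and biaryl bonds offer no sp3 carbon and should survive. Hydrolysis of the aryloxyboron species releases the ten phenols, which are kept under argon to prevent oxidation.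

## Compound list

1 | 4-methoxyphenol | COc1ccc(O)cc1 | starting material
2 | 2-hydroxy-5-methoxybenzene-1,3-dicarbaldehyde | COc1cc(C=O)c(O)c(C=O)c1 | intermediate
3 | 2-fluorobenzene-1,3-dicarbaldehyde | O=Cc1cccc(C=O)c1F | starting material
4 | 2-(2,6-diformylphenoxy)-5-methoxybenzene-1,3-dicarbaldehyde | COc1cc(C=O)c(Oc2c(C=O)cccc2C=O)c(C=O)c1 | intermediate
5 | 2-[2,6-bis(formyloxy)phenoxy]-5-methoxy-1,3-phenylene diformate | COc1cc(OC=O)c(Oc2c(OC=O)cccc2OC=O)c(OC=O)c1 | intermediate
6 | 2-(2,6-dihydroxyphenoxy)-5-methoxybenzene-1,3-diol | COc1cc(O)c(Oc2c(O)cccc2O)c(O)c1 | intermediate
7 | 2-(2,6-dimethoxyphenoxy)-1,3,5-trimethoxybenzene | COc1cc(OC)c(Oc2c(OC)cccc2OC)c(OC)c1 | intermediate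
8 | 2-bromo-4-(2,6-dimethoxyphenoxy)-1,3,5-trimethoxybenzene | COc1cc(OC)c(Oc2c(OC)cccc2OC)c(OC)c1Br | intermediate
9 | (2,4,6-trimethoxyphenyl)boronic acid | COc1cc(OC)c(B(O)O)c(OC)c1 | starting material
10 | 3-(2,6-dimethoxyphenoxy)-2,2',4,4',6,6'-hexamethoxy-1,1'-biphenyl | COc1cc(OC)c(-c2c(OC)cc(OC)c(Oc3c(OC)cccc3OC)c2OC)c(OC)c1 | intermediate
11 | 2-{4-[(2,2',4,4',6,6'-hexamethoxy-[1,1'-biphenyl]-3-yl)oxy]-3,5-dimethoxyphenyl}-4,4,5,5-tetramethyl-1,3,2-dioxaborolane | COc1cc(OC)c(-c2c(OC)cc(OC)c(Oc3c(OC)cc(B4OC(C)(C)C(C)(C)O4)cc3OC)c2OC)c(OC)c1 | intermediate
12 | 4-[(2,2',4,4',6,6'-hexamethoxy-[1,1'-biphenyl]-3-yl)oxy]-3,5-dimethoxyphenol | COc1cc(OC)c(-c2c(OC)cc(OC)c(Oc3c(OC)cc(O)cc3OC)c2OC)c(OC)c1 | intermediate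
13 | (3,5-dimethoxyphenyl)boronic acid | COc1cc(OC)cc(B(O)O)c1 | starting material
14 | 3-[4-(3,5-dimethoxyphenoxy)-2,6-dimethoxyphenoxy]-2,2',4,4',6,6'-hexamethoxy-1,1'-biphenyl | COc1cc(OC)cc(Oc2cc(OC)c(Oc3c(OC)cc(OC)c(-c4c(OC)cc(OC)cc4OC)c3OC)c(OC)c2)c1 | intermediate
15 | 3-[4-(3,5-dihydroxyphenoxy)-2,6-dihydroxyphenoxy]-[1,1'-biphenyl]-2,2',4,4',6,6'-hexol | Oc1cc(O)cc(Oc2cc(O)c(Oc3c(O)cc(O)c(-c4c(O)cc(O)cc4O)c3O)c(O)c2)c1 | target

## Step count and least certain steps

Total step count: 9. Longest linear sequence: 9 steps (1 to 15; compounds 3, 9 and 13 enter as bought pieces).

Step 3 (key step). The most likely failure is hydride migration in place of aryl migration at one or more of the four Criegee adducts, leading to carboxylic acids. Each ring starts with two electron-withdrawing formyl groups, and the twisted ether oxygen must serve two rings. Stalling before the fourth oxidation and ipso substitution at the activated ether are secondary risks. The fallback sets out from 3 and comes back at 7. SNAr of 3 with purchased 2,4,6-trimethoxyphenol F1 (K2CO3, DMF) would give 2-(2,4,6-trimethoxyphenoxy)benzene-1,3-dicarbaldehyde F2. A twofold Baeyer–Villiger oxidation (mCPBA, then acidic methanol) would give 2-(2,4,6-trimethoxyphenoxy)benzene-1,3-diol F3, and methylation (MeI, K2CO3) would give 7. The ring C oxygens are bought in this variant, the ether lone pair is no longer contested by formyl groups on ring C, and only two migrations are needed. The price is that the four-in-one oxygen installation is given up.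

Step 2. The addition of the doubly stabilised, doubly ortho-substituted phenoxide may be slow. Hydrolysis of the fluoride by traces of water and aryloxide exchange at the activated product could then compete. The fallback sets out from 2 and comes back at 4. Acetalisation of both formyl groups with ethylene glycol (TsOH, toluene, water removal) would give 2,6-bis(1,3-dioxolan-2-yl)-4-methoxyphenol F4, whose phenoxide is far more nucleophilic. SNAr with 3 would give 2-[2,6-bis(1,3-dioxolan-2-yl)-4-methoxyphenoxy]benzene-1,3-dicarbaldehyde F5, in which ring C is no longer activated towards exchange. Aqueous HCl in THF would then unmask the aldehydes to give 4.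

Step 6. Protodeboronation of the 2,6-dialkoxyarylboronic acid may outrun transmetalation onto a hindered arylpalladium intermediate, and reductive elimination to a tetra-ortho-substituted biaryl is slow. The fallback sets out from 8 and comes back at 10. Lithiation of purchased 1,3,5-trimethoxybenzene F6 with n-BuLi and transmetalation with ZnCl2 would give (2,4,6-trimethoxyphenyl)zinc chloride F7. A Negishi coupling of F7 with 8 (Pd2(dba)3, RuPhos, THF, 70 °C) would give 10. The organozinc reagent cannot protodeboronate and transmetalates readily.

Step 8. Oxidative side reactions under copper and O2 are the risk: homocoupling and hydroxylation of the boronic acid, and oxidation of the electron-rich phenol before the C–O bond forms. The fallback sets out from 12 and comes back at 14. An Ullmann-type coupling of 12 with purchased 1-bromo-3,5-dimethoxybenzene F8 (CuI, N,N-dimethylglycine, Cs2CO3, dioxane, 90 °C, argon) would give 14 without any oxidant.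

## Further compounds

F1 | step 3 | 2,4,6-trimethoxyphenol | COc1cc(OC)c(O)c(OC)c1
F2 | step 3 | 2-(2,4,6-trimethoxyphenoxy)benzene-1,3-dicarbaldehyde | COc1cc(OC)c(Oc2c(C=O)cccc2C=O)c(OC)c1
F3 | step 3 | 2-(2,4,6-trimethoxyphenoxy)benzene-1,3-diol | COc1cc(OC)c(Oc2c(O)cccc2O)c(OC)c1
F4 | step 2 | 2,6-bis(1,3-dioxolan-2-yl)-4-methoxyphenol | COc1cc(C2OCCO2)c(O)c(C2OCCO2)c1
F5 | step 2 | 2-[2,6-bis(1,3-dioxolan-2-yl)-4-methoxyphenoxy]benzene-1,3-dicarbaldehyde | COc1cc(C2OCCO2)c(Oc2c(C=O)cccc2C=O)c(C2OCCO2)c1
F6 | step 6 | 1,3,5-trimethoxybenzene | COc1cc(OC)cc(OC)c1
F7 | step 6 | (2,4,6-trimethoxyphenyl)zinc chloride | COc1cc(OC)c([Zn]Cl)c(OC)c1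
F8 | step 8 | 1-bromo-3,5-dimethoxybenzene | COc1cc(Br)cc(OC)c1
A1 | alternative 1 | rac-4-[(tert-butyldimethylsilyl)oxy]-4-(1-ethoxyethenyl)-3-methoxy-2-(2,4,6-trimethoxyphenyl)cyclobut-2-en-1-one | O=C1C(c2c(OC)cc(OC)cc2OC)=C(OC)C1(O[Si](C)(C)C(C)(C)C)C(=C)OCC
A2 | alternative 1 | 4-(tert-butyldimethylsilyloxy)-5-ethoxy-3-methoxy-2-(2,4,6-trimethoxyphenyl)phenol | CCOc1cc(O)c(-c2c(OC)cc(OC)cc2OC)c(OC)c1O[Si](C)(C)C(C)(C)C
A3 | alternative 2 | 6-({3-[4-(3,5-dimethoxyphenoxy)-2,6-dimethoxyphenoxy]-2,4,6-trimethoxyphenyl}methyl)-4-methoxy-2H-pyran-2-one | COC1=CC(=O)OC(Cc2c(OC)cc(OC)c(Oc3c(OC)cc(Oc4cc(OC)cc(OC)c4)cc3OC)c2OC)=C1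
A4 | alternative 2 | 2-{3-[4-(3,5-dimethoxyphenoxy)-2,6-dimethoxyphenoxy]-2,4,6-trimethoxyphenyl}-5-methoxybenzene-1,3-diol | COc1cc(O)c(-c2c(OC)cc(OC)c(Oc3c(OC)cc(Oc4cc(OC)cc(OC)c4)cc3OC)c2OC)c(O)c1
A5 | alternative 3 | rac-3-ethoxy-4-[(2,2',4,4',6,6'-hexamethoxy-[1,1'-biphenyl]-3-yl)oxy]cyclobut-2-en-1-one | CCOC1=CC(=O)C1Oc1c(OC)cc(OC)c(-c2c(OC)cc(OC)cc2OC)c1OC
A6 | alternative 3 | 1-(ethynyloxy)-3,5-dimethoxybenzene | C#COc1cc(OC)cc(OC)c1
A7 | alternative 3 | 5-(3,5-dimethoxyphenoxy)-3-ethoxy-2-[2,4,6-trimethoxy-3-(2,4,6-trimethoxyphenyl)phenoxy]phenol | CCOc1cc(Oc2cc(OC)cc(OC)c2)cc(O)c1Oc1c(OC)cc(OC)c(-c2c(OC)cc(OC)cc2OC)c1OC
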